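## Retrosynthetic overview
1. Last operations: remove the silyl groups from the two primary alcohols, and before that put the (Z)-angelate on the C6 hydroxyl of a hydroxy α-methylene lactone.
2. Ring B (the lactone, closed last): C11–C12 and C12–O8 come from a palladium-catalysed cyclocarbonylation of a cis-7-ethynyl-8-ol.
3. C7–C11: a hydroxyl-directed alkynylalane opens a 6β,7β-epoxide with inversion at C7. The epoxide comes from the cis-diol by double inversion at C6.
4. C4–C5 and the C4 stereocentre: a new amide-directed, iridium-catalysed, branch-selective asymmetric hydroalkenylation of a pentenyl silyl ether by the vinylic C5–H.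
5. Ring A (C5–C10 with C14, and the C6 and C8 configurations) is taken intact from (−)-shikimic acid. Ring order: A is given, B is closed at the end.

## Conventions and assumption
- **Numbering (seco-eudesmanolide).** Ring A is C5–C10 with C5=C10. C14 sits on C10. The side chain C4(C15H3)–C3–C2–C1 sits on C5. The lactone is C7–C11(=C13)–C12(=O)–O–C8.
- **Faces.** β is the face of the C6 oxygen and α is the opposite face.
- **Mapping.** Shikimic acid C1, C2, C3, C4, C5, C6, CO2H correspond to C10, C5, C6, C7, C8, C9, C14.
- **Target.** (4R,6S,7R,8R), cis-fused lactone (7α-C11, 8α-O), 6β-O-angelate.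
- **Abbreviations.** TBDPS = tert-butyldiphenylsilyl. BArF4 = tetrakis[3,5-bis(trifluoromethyl)phenyl]borate.
- **Assumption.** The bisphosphite enantiomer leading to 4R in step 5 is chosen by trial and is taken as the one matched to the substrate.

## Route

Step 1
Reactants: 1 (−)-shikimic acid
Product: 2 shikimic acid 6,7-acetonide (3,4-O-isopropylideneshikimic acid; free 8α-OH)
Conditions: Me2C(OMe)2, p-TsOH·H2O (cat.), acetone, rt
Reagents that add atoms: 2,2-dimethoxypropane COC(C)(C)OC
Why: Acid-catalysed transketalisation selects the only cis-1,2-diol (6β,7β), because the cis-fused dioxolane is much less strained than a trans-fused one, and no stereocentre is touched.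

Step 2
Reactants: 2 shikimic acid 6,7-acetonide
Product: 3 N,N-diethylamide acetonide (C14 = CONEt2; free 8α-OH)
Conditions: Et2NH, EDC, HOBt (cat.), CH2Cl2, 0 °C to rt
Reagents that add atoms: diethylamine CCNCC
Why: In this carbodiimide/HOBt amide coupling the amine outcompetes the secondary C8 hydroxyl, and the product carries the Lewis-basic directing group needed in step 5.

Step 3
Reactants: 3 N,N-diethylamide acetonide
Product: 4 8α-O-acetyl N,N-diethylamide acetonide
Conditions: Ac2O, pyridine, DMAP (cat.), CH2Cl2, 0 °C to rt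
Reagents that add atoms: acetic anhydride CC(=O)OC(C)=O
Why: DMAP-catalysed acylation masks the carbinol against iridium-mediated dehydrogenation in step 5, and the acetate falls off at no extra cost in step 10.

Step 4
Reactants: 5 pent-4-en-1-ol
Product: 6 tert-butyl(pent-4-en-1-yloxy)diphenylsilane
Conditions: TBDPSCl, imidazole, CH2Cl2, rt
Reagents that add atoms: tert-butyldiphenylsilyl chloride CC(C)(C)[Si](Cl)(c1ccccc1)c1ccccc1
Why: Standard imidazole-promoted silylation gives an ether that survives the weak acid, base and Lewis acids used later.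

Step 5
Reactants: 4 8α-O-acetyl N,N-diethylamide acetonide; 6 tert-butyl(pent-4-en-1-yloxy)diphenylsilane
Product: 7 C5-alkylated enamide (4 bearing at C5 the (R)-5-(TBDPS-oxy)pentan-2-yl group; 4R)
Conditions: [Ir(cod)2]BArF4 (5 mol %), Chiraphite = pentane-2,4-diyl bis(3,3′-di-tert-butyl-5,5′-dimethoxybiphenyl-2,2′-diyl phosphite) (6 mol %, enantiomer chosen for the 4R product), 6 (3 equiv), 1,4-dioxane, 110 °C
Reagents that add atoms: none
Why: Proposed new method: the amide oxygen binds the cationic monovalent iridium centre and steers oxidative addition into the only cis β-vinylic C–H bond (C5–H), giving a five-membered iridacycle hydride of trivalent iridium; the π-acidic, wide-bite-angle bisphosphite destabilises the linear pathway, so the α-olefin 6 forms the C–C bond at its internal carbon; the chiral pocket, reinforced by the β-face acetonide next to C5, selects the olefin face that gives 4R; C–H reductive elimination then releases 7, whose twisted amide binds poorly, so product inhibition should be small, and no second vinylic C–H is available for over-alkylation; β-oxygen elimination from the alkenyl–iridium species is excluded because it would need a cyclic allene; the closest known reaction types are the amide- and anilide-directed iridium-catalysed branch-selective enantioselective hydroarylation of α-olefins and the carbonyl-directed iridium-catalysed vinylic C–H borylation of cyclohexene-1-carboxylates, and to my knowledge neither has been used to alkylate the β-C–H of a cyclic acrylamide to a tetrasubstituted alkene.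

Step 6
Reactants: 7 C5-alkylated enamide
Product: 9 C14 allylic alcohol, via enal 8 (not isolated)
Conditions: a) Cp2Zr(H)Cl (2 equiv), THF, rt, then aq. NH4Cl; b) crude 8, NaBH4, CeCl3·7H2O, MeOH, −20 °C
Reagents that add atoms: water O
Why: Chemoselective hydrozirconation of the tertiary amide leaves acetate, ketal and silyl ether alone and gives the enal on aqueous quench (its oxygen comes from the water), and immediate Luche 1,2-reduction avoids γ-deprotonation at C4 or C6, so no stereocentre is formed or lost.

Step 7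
Reactants: 9 C14 allylic alcohol
Product: 10 1,14-bis-TBDPS ether (acetonide and 8α-acetate retained)
Conditions: TBDPSCl, imidazole, DMF, rt
Reagents that add atoms: tert-butyldiphenylsilyl chloride CC(C)(C)[Si](Cl)(c1ccccc1)c1ccccc1
Why: Silylation of the only free hydroxyl gives both primary alcohols the same group, so one operation removes them at the end.

Step 8
Reactants: 10 1,14-bis-TBDPS ether
Product: 11 6β,7β-diol 8α-acetate
Conditions: AcOH–H2O–THF (4:1:1), 40 °C
Reagents that add atoms: none
Why: Acid-catalysed ketal hydrolysis proceeds through the dioxolanyl oxocarbenium ion far faster than ionisation of the allylic C6–O bond, and TBDPS ethers and the acetate tolerate this weak acid.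

Step 9
Reactants: 11 6β,7β-diol 8α-acetate
Product: 13 bromo diacetate (6α-Br, 7β-OAc, 8α-OAc), via cyclic orthoacetate 12 (not isolated)
Conditions: a) MeC(OMe)3, PPTS (cat.), CH2Cl2, rt, evaporate; b) AcBr, CH2Cl2, 0 °C
Reagents that add atoms: trimethyl orthoacetate COC(C)(OC)OC; acetyl bromide CC(=O)Br
Why: In this Kolb–Sharpless sequence the cis-diol orthoacetate is turned by AcBr into the 6,7-acetoxonium ion, which bromide opens by SN2 attack at the allylic C6 from the α face (first inversion at C6); opening at C7 would lead to the same β-epoxide in step 10.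

Step 10
Reactants: 13 bromo diacetate
Product: 14 6β,7β-epoxy-8α-ol
Conditions: K2CO3, MeOH, 0 °C
Reagents that add atoms: none
Why: Methanolysis frees both alkoxides and the 7β-alkoxide displaces the antiperiplanar 6α-bromide (intramolecular Williamson closure, second inversion at C6), so C6 keeps its β-oxygen, while low temperature and short time hold back Payne migration to the 8α-OH.

Step 11
Reactants: 14 6β,7β-epoxy-8α-ol
Product: 16 7α-ethynyl-6β,8α-diol, via silylalkyne diol 15 (not isolated)
Conditions: a) Me3SiC≡CH, n-BuLi, toluene, 0 °C; Et2AlCl, 0 °C; then 14, 0 °C to rt; aq. potassium sodium tartrate; b) crude 15, K2CO3 (cat.), MeOH, rt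
Reagents that add atoms: trimethylsilylacetylene C#C[Si](C)(C)C
Why: In this hydroxyl-directed alkynylalane epoxide opening the 8α-OH becomes an aluminium alkoxide that hands the alkynyl group to the neighbouring C7 from the α face through a five-membered transition state, which coincides with trans-diaxial (Fürst–Plattner) opening of the conformer with equatorial C8–O and avoids the hindered allylic C6, so C7 is inverted (7α-C, cis to 8α-O), the oxygen stays on C6 (6β), and methanolysis then removes the C-silyl group.

Step 12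
Reactants: 16 7α-ethynyl-6β,8α-diol
Product: 17 6β-hydroxy α-methylene cis-lactone (1,14-bis-TBDPS)
Conditions: PdCl2 (5 mol %), thiourea (10 mol %), CO (1 atm), acetone, 50 °C
Reagents that add atoms: carbon monoxide [C-]#[O+]
Why: In this palladium-catalysed cyclocarbonylation (intramolecular alkoxycarbonylation) of a homopropargylic alcohol, a carboalkoxy complex of divalent palladium formed from CO and the equatorial 8α-OH, which is gauche to the axial 7α-ethynyl group, adds syn to the alkyne at its internal carbon and protonolysis gives the exo-methylene cis-lactone, whereas the 6β-OH is antiperiplanar to the ethynyl group and cannot close a ring; no stereocentre changes.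

Step 13
Reactants: 18 angelic acid ((Z)-2-methylbut-2-enoic acid)
Product: 19 angelic 2,4,6-trichlorobenzoic anhydride
Conditions: 2,4,6-Cl3C6H2COCl, Et3N, toluene, rt; filter and concentrate
Reagents that add atoms: 2,4,6-trichlorobenzoyl chloride O=C(Cl)c1c(Cl)cc(Cl)cc1Cl
Why: Yamaguchi-type mixed anhydride formation activates the acid without a nucleophilic catalyst, so the Z alkene does not isomerise to the tiglate.

Step 14
Reactants: 17 6β-hydroxy α-methylene cis-lactone; 19 angelic 2,4,6-trichlorobenzoic anhydride
Product: 20 6β-O-angelate (1,14-bis-TBDPS ether of the target)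
Conditions: 19 (4 equiv), BHT (cat.), toluene, 80 °C
Reagents that add atoms: none
Why: In this thermal acylation the hindered C6 alcohol attacks the angeloyl carbonyl because the di-ortho-chloro aroyl carbonyl is shielded, and the absence of DMAP keeps the Z geometry; C6 keeps its configuration because the C–O bond is not broken.

Step 15
Reactants: 20 6β-O-angelate
Product: 21 target CNP0106570.2, (4R,6S,7R,8R)
Conditions: HF·pyridine, pyridine, THF, 0 °C to rt
Reagents that add atoms: none
Why: Buffered fluoride-mediated desilylation cleaves both primary TBDPS ethers and leaves the angelate, the allylic ester linkage and the α-methylene lactone untouched.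

## Compound list
1 | (−)-shikimic acid, (3R,4S,5R) | O[C@@H]1CC(C(=O)O)=C[C@@H](O)[C@H]1O | starting material
2 | shikimic acid 6,7-acetonide | O[C@@H]1CC(C(=O)O)=C[C@H]2OC(C)(C)O[C@@H]12 | intermediate
3 | N,N-diethylamide acetonide | O[C@@H]1CC(C(=O)N(CC)CC)=C[C@H]2OC(C)(C)O[C@@H]12 | intermediate
4 | 8α-O-acetyl N,N-diethylamide acetonide | CC(=O)O[C@@H]1CC(C(=O)N(CC)CC)=C[C@H]2OC(C)(C)O[C@@H]12 | intermediate
5 | pent-4-en-1-ol | C=CCCCO | starting material
6 | tert-butyl(pent-4-en-1-yloxy)diphenylsilane | C=CCCCO[Si](c1ccccc1)(c1ccccc1)C(C)(C)C | intermediate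
7 | C5-alkylated enamide (4R) | CC(=O)O[C@@H]1CC(C(=O)N(CC)CC)=C([C@H](C)CCCO[Si](c3ccccc3)(c3ccccc3)C(C)(C)C)[C@H]2OC(C)(C)O[C@@H]12 | intermediate
8 | enal (C14 aldehyde) | CC(=O)O[C@@H]1CC(C=O)=C([C@H](C)CCCO[Si](c3ccccc3)(c3ccccc3)C(C)(C)C)[C@H]2OC(C)(C)O[C@@H]12 | intermediate
9 | C14 allylic alcohol | CC(=O)O[C@@H]1CC(CO)=C([C@H](C)CCCO[Si](c3ccccc3)(c3ccccc3)C(C)(C)C)[C@H]2OC(C)(C)O[C@@H]12 | intermediate
10 | 1,14-bis-TBDPS ether | CC(=O)O[C@@H]1CC(CO[Si](c4ccccc4)(c4ccccc4)C(C)(C)C)=C([C@H](C)CCCO[Si](c3ccccc3)(c3ccccc3)C(C)(C)C)[C@H]2OC(C)(C)O[C@@H]12 | intermediate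
11 | 6β,7β-diol 8α-acetate | CC(=O)O[C@@H]1CC(CO[Si](c4ccccc4)(c4ccccc4)C(C)(C)C)=C([C@H](C)CCCO[Si](c3ccccc3)(c3ccccc3)C(C)(C)C)[C@@H](O)[C@H]1O | intermediate
12 | cyclic 6,7-orthoacetate (epimers at the orthoester carbon) | CC(=O)O[C@@H]1CC(CO[Si](c4ccccc4)(c4ccccc4)C(C)(C)C)=C([C@H](C)CCCO[Si](c3ccccc3)(c3ccccc3)C(C)(C)C)[C@H]2OC(C)(OC)O[C@@H]12 | intermediate
13 | bromo diacetate (6α-Br, 7β-OAc, 8α-OAc) | CC(=O)O[C@@H]1CC(CO[Si](c4ccccc4)(c4ccccc4)C(C)(C)C)=C([C@H](C)CCCO[Si](c3ccccc3)(c3ccccc3)C(C)(C)C)[C@H](Br)[C@H]1OC(C)=O | intermediate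
14 | 6β,7β-epoxy-8α-ol | O[C@@H]1CC(CO[Si](c4ccccc4)(c4ccccc4)C(C)(C)C)=C([C@H](C)CCCO[Si](c3ccccc3)(c3ccccc3)C(C)(C)C)[C@H]2O[C@@H]12 | intermediate
15 | 7α-(trimethylsilylethynyl)-6β,8α-diol | O[C@@H]1CC(CO[Si](c4ccccc4)(c4ccccc4)C(C)(C)C)=C([C@H](C)CCCO[Si](c3ccccc3)(c3ccccc3)C(C)(C)C)[C@@H](O)[C@@H]1C#C[Si](C)(C)C | intermediate
16 | 7α-ethynyl-6β,8α-diol | O[C@@H]1CC(CO[Si](c4ccccc4)(c4ccccc4)C(C)(C)C)=C([C@H](C)CCCO[Si](c3ccccc3)(c3ccccc3)C(C)(C)C)[C@@H](O)[C@@H]1C#C | intermediate
17 | 6β-hydroxy α-methylene cis-lactone, 1,14-bis-TBDPS | C=C1C(=O)O[C@@H]2CC(CO[Si](c4ccccc4)(c4ccccc4)C(C)(C)C)=C([C@H](C)CCCO[Si](c3ccccc3)(c3ccccc3)C(C)(C)C)[C@@H](O)[C@H]12 | intermediate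
18 | angelic acid | C/C=C(/C)C(=O)O | starting material
19 | angelic 2,4,6-trichlorobenzoic anhydride | C/C=C(/C)C(=O)OC(=O)c1c(Cl)cc(Cl)cc1Cl | intermediate
20 | 6β-O-angelate, 1,14-bis-TBDPS | C=C1C(=O)O[C@@H]2CC(CO[Si](c4ccccc4)(c4ccccc4)C(C)(C)C)=C([C@H](C)CCCO[Si](c3ccccc3)(c3ccccc3)C(C)(C)C)[C@@H](OC(=O)/C(C)=C\C)[C@H]12 | intermediate
21 | CNP0106570.2, (4R,6S,7R,8R) | C=C1C(=O)O[C@@H]2CC(CO)=C([C@H](C)CCCO)[C@@H](OC(=O)/C(C)=C\C)[C@H]12 | target

## Totals
- Total step count: 15.
- Longest linear sequence: 13 (steps 1–3, 5–12, 14, 15, from 1).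

## The three steps most likely to fail

**Risk 1, step 5 (the proposed new step).** Possible failures are no turnover at the hindered C5–H, isomerisation of 6 to internal olefins, formation of the linear product, or weak control at C4.

The fallback uses known chemistry only. It sets out from 4 and comes back at 7.
- Amide-directed vinylic C–H iodination of 4 ([Cp*RhCl2]2, AgSbF6, N-iodosuccinimide, pivalic acid, 1,2-dichloroethane, 60 °C) gives the 5-iodo enamide F1.
- Separately, pent-4-yn-1-ol is hydroiodinated in the Markovnikov sense (NaI, Me3SiCl, H2O, MeCN) to 4-iodopent-4-en-1-ol F2, which is silylated (TBDPSCl, imidazole) to the iodoalkene silyl ether F3.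
- Iodine–lithium exchange (t-BuLi, Et2O, −78 °C) followed by ZnBr2 gives the alkenylzinc bromide F4.
- Negishi coupling of F4 with F1 (Pd(PPh3)4, THF, 50 °C) gives the cross-conjugated diene F5.
- Asymmetric hydrogenation of the 1,1-disubstituted alkene of F5 ([Ir(cod)((S)-tBu-PHOX)]BArF4, H2 at 1–5 bar, CH2Cl2; ligand antipode chosen for 4R) sets C4 and gives 7. The tetrasubstituted ring alkene is too hindered to react, and any C4 epimer is removed by chromatography at 9.

**Risk 2, step 11.** The alane may act mainly as a Lewis acid and deliver the alkyne to the allylic C6. It may also trigger rearrangement of the vinyl epoxide, or Payne migration may scramble the epoxide.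

The fallback replaces the external nucleophile by a tethered one. It sets out from 14 and comes back at 17, so it also bypasses step 12.
- The 8α-OH of 14 is esterified with diethylphosphonoacetic acid (DCC, DMAP cat., CH2Cl2) to give the epoxy phosphonoacetate F6.
- Deprotonation (NaH, THF, 0 °C to rt) gives a phosphoryl-stabilised carbanion held on the α face. It reaches C7 most easily, in a 5-exo-tet, enolexo closure, although 6-endo attack at the allylic C6 cannot be excluded. This gives the α-phosphono cis-lactone F7 with the 6β-OH set free.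
- Horner–Wadsworth–Emmons methylenation (aq. formaldehyde, K2CO3, THF) gives 17.

**Risk 3, step 12.** Possible failures are 5-endo cycloisomerisation of the alkynol, ionisation of the allylic C6 alcohol, or competing closure onto the 6β-OH.

The fallback builds the lactone from the alkyne carbons alone and adds C13 afterwards. It sets out from 16 and comes back at 17.
- Ruthenium-catalysed cycloisomerisation–oxidation through a vinylidene and an oxacarbene (CpRuCl(cod), tri(2-furyl)phosphine, N-hydroxysuccinimide, NaHCO3, Bu4NPF6, DMF–H2O, 95 °C) turns the terminal alkyne carbon into C12 and gives the saturated hydroxy cis-lactone F8.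
- Formation of the dianion (LiN(iPr)2, 2.3 equiv, THF, −78 °C) and trapping with dimethylmethyleneiminium iodide gives the Mannich base F9.
- MeI gives the methiodide F10, and elimination with aq. NaHCO3 gives 17.

## Further compounds
F1 | step 5 | 5-iodo enamide | CC(=O)O[C@@H]1CC(C(=O)N(CC)CC)=C(I)[C@H]2OC(C)(C)O[C@@H]12
F2 | step 5 | 4-iodopent-4-en-1-ol | C=C(I)CCCO
F3 | step 5 | iodoalkene silyl ether | C=C(I)CCCO[Si](c1ccccc1)(c1ccccc1)C(C)(C)C
F4 | step 5 | alkenylzinc bromide | C=C([Zn]Br)CCCO[Si](c1ccccc1)(c1ccccc1)C(C)(C)C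
F5 | step 5 | cross-conjugated diene | CC(=O)O[C@@H]1CC(C(=O)N(CC)CC)=C(C(=C)CCCO[Si](c3ccccc3)(c3ccccc3)C(C)(C)C)[C@H]2OC(C)(C)O[C@@H]12
F6 | step 11 | epoxy phosphonoacetate | CCOP(=O)(OCC)CC(=O)O[C@@H]1CC(CO[Si](c4ccccc4)(c4ccccc4)C(C)(C)C)=C([C@H](C)CCCO[Si](c3ccccc3)(c3ccccc3)C(C)(C)C)[C@H]2O[C@@H]12
F7 | step 11 | α-phosphono cis-lactone (C11 epimers) | CCOP(=O)(OCC)C1C(=O)O[C@@H]2CC(CO[Si](c4ccccc4)(c4ccccc4)C(C)(C)C)=C([C@H](C)CCCO[Si](c3ccccc3)(c3ccccc3)C(C)(C)C)[C@@H](O)[C@H]12
F8 | step 12 | saturated hydroxy cis-lactone | C1C(=O)O[C@@H]2CC(CO[Si](c4ccccc4)(c4ccccc4)C(C)(C)C)=C([C@H](C)CCCO[Si](c3ccccc3)(c3ccccc3)C(C)(C)C)[C@@H](O)[C@H]12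
F9 | step 12 | Mannich base (C11 epimers) | CN(C)CC1C(=O)O[C@@H]2CC(CO[Si](c4ccccc4)(c4ccccc4)C(C)(C)C)=C([C@H](C)CCCO[Si](c3ccccc3)(c3ccccc3)C(C)(C)C)[C@@H](O)[C@H]12
F10 | step 12 | methiodide | C[N+](C)(C)CC1C(=O)O[C@@H]2CC(CO[Si](c4ccccc4)(c4ccccc4)C(C)(C)C)=C([C@H](C)CCCO[Si](c3ccccc3)(c3ccccc3)C(C)(C)C)[C@@H](O)[C@H]12.[I-]
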